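## Retrosynthetic overview

1. Monotesone A ⇒ (global desilylation) its tris-TBS ether ⇒ cut between C2 of ring C and C1' of ring B ⇒ a flat, achiral 5,7-bis(silyloxy)chromone and a B-ring boronic acid that already carries the 4'-O-prenyl group.
2. Enabling feature: C2, the only stereocentre, bears ring B, is bound to O1 and lies β to the C4 ketone of ring C. With two hydrogens fewer (C2=C3), the unit O1–C2=C3–C4=O is a cyclic enone whose β-carbon accepts an aryl–rhodium species, so one catalytic step makes the bond, sets C2 and brings ring C to its final oxidation level.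
3. The B-ring pattern (3'-OH beside 4'-O-prenyl, carbon substituent para to the ether) is fixed without regiochemical doubt from 4-bromo-2-iodophenol: O-prenylation, C–I → C–OH, silylation, C–Br → C–B(OH)2.
4. Ring order: no ring is closed in the route. Rings A and C enter together as commercial 5,7-dihydroxychromone and ring B as the halophenol; ring C passes from 4-pyranone to 2,3-dihydro-4-pyranone in the key step.
5. All three phenols carry the same TBS group, so a single weakly acidic fluoride step follows the creation of the base-sensitive stereocentre.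

Key step: step 6

Assumption: the (S)-configured biaryl bisphosphine is taken to deliver the aryl group to the Re face of C2 (O1 > C3 > H), by analogy with 2-cyclohexenone, where (S)-biaryl bisphosphines lead to the (S)-3-aryl ketone of the same spatial sense; should the sense be opposite, the equally available (R)-ligand is used.

## Route

Step 1
Reactants: 1 4-bromo-2-iodophenol; 2 1-bromo-3-methylbut-2-ene (prenyl bromide)
Product: 3 4-bromo-2-iodo-1-[(3-methylbut-2-en-1-yl)oxy]benzene
Conditions: K2CO3 (1.5 equiv), DMF, rt
Reagents that add atoms: none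
Why: Williamson ether synthesis, in which the phenoxide of 1 displaces the primary allylic bromide by SN2 and a carbonate base in a polar aprotic solvent favours O- over C-alkylation.

Step 2
Reactants: 3 4-bromo-2-iodo-1-[(3-methylbut-2-en-1-yl)oxy]benzene
Product: 6 5-bromo-2-[(3-methylbut-2-en-1-yl)oxy]phenol, via arylmagnesium chloride 4 (not isolated), via dimethyl arylboronate 5 (not isolated)
Conditions: i-PrMgCl (1.1 equiv), THF, −40 °C; B(OMe)3 (1.5 equiv), −40 °C → rt; 30% aq H2O2, 0 °C → rt
Reagents that add atoms: hydrogen peroxide, OO (phenol O of 6); for the intermediates: isopropylmagnesium chloride, CC(C)[Mg]Cl (MgCl of 4); trimethyl borate, COB(OC)OC (B(OMe)2 of 5)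
Why: Iodine–magnesium exchange is far faster at the C–I bond (also ortho to the coordinating ether O) than at C–Br, and borylation followed by boronate oxidation (1,2-aryl shift to hydroperoxide oxygen) uses a nucleophilic oxidant that leaves the prenyl alkene untouched.

Step 3
Reactants: 6 5-bromo-2-[(3-methylbut-2-en-1-yl)oxy]phenol
Product: 7 {5-bromo-2-[(3-methylbut-2-en-1-yl)oxy]phenoxy}(tert-butyl)dimethylsilane
Conditions: TBSCl (1.2 equiv), imidazole (2 equiv), CH2Cl2, rt
Reagents that add atoms: tert-butyldimethylsilyl chloride, CC(C)(C)[Si](C)(C)Cl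
Why: Standard imidazole-promoted O-silylation of an unhindered phenol, which removes the acidic proton before the organolithium step.

Step 4
Reactants: 7 {5-bromo-2-[(3-methylbut-2-en-1-yl)oxy]phenoxy}(tert-butyl)dimethylsilane
Product: 10 {3-[(tert-butyldimethylsilyl)oxy]-4-[(3-methylbut-2-en-1-yl)oxy]phenyl}boronic acid, via aryllithium 8 (not isolated), via lithium aryltriisopropoxyborate 9 (not isolated)
Conditions: B(Oi-Pr)3 (1.3 equiv), then n-BuLi (1.1 equiv, added last), THF, −78 → −20 °C; 1 M aq HCl to pH 5–6
Reagents that add atoms: triisopropyl borate, CC(C)OB(OC(C)C)OC(C)C (B); water, O (the two OH on boron); for the intermediates: n-butyllithium, [Li]CCCC (Li of 8 and 9)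
Why: Bromine–lithium exchange with in situ borate trapping outruns allylic deprotonation at −78 °C, the lithium sits meta to the silyloxy group so no O→C silyl shift can occur, and mild acidic hydrolysis should spare both the aryl silyl ether and the prenyl ether.

Step 5
Reactants: 11 5,7-dihydroxy-4H-chromen-4-one (5,7-dihydroxychromone)
Product: 12 5,7-bis[(tert-butyldimethylsilyl)oxy]-4H-chromen-4-one
Conditions: TBSOTf (2.6 equiv), 2,6-lutidine (4 equiv), CH2Cl2, 0 °C → rt; aq NaHCO3 work-up
Reagents that add atoms: tert-butyldimethylsilyl triflate, CC(C)(C)[Si](C)(C)OS(=O)(=O)C(F)(F)F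
Why: O-silylation with a silyl triflate and a hindered pyridine base is forceful enough for the chelated 5-OH as well as the free 7-OH, and any O4-silylated benzopyrylium salt reverts to the chromone on aqueous work-up.

Step 6
Reactants: 10 {3-[(tert-butyldimethylsilyl)oxy]-4-[(3-methylbut-2-en-1-yl)oxy]phenyl}boronic acid; 12 5,7-bis[(tert-butyldimethylsilyl)oxy]-4H-chromen-4-one
Product: 13 (2S)-5,7-bis[(tert-butyldimethylsilyl)oxy]-2-{3-[(tert-butyldimethylsilyl)oxy]-4-[(3-methylbut-2-en-1-yl)oxy]phenyl}-2,3-dihydro-4H-chromen-4-one
Conditions: [Rh(OH)(cod)]2 (2.5 mol %), (S)-MeO-F12-BIPHEP [(S)-6,6'-dimethoxybiphenyl-2,2'-diylbis{bis(3,4,5-trifluorophenyl)phosphine}] (5.5 mol %), 10 (2 equiv), toluene/H2O 10:1, 25 → 40 °C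
Reagents that add atoms: none
Why: Transmetalation of 10 to the hydroxorhodium(I) complex gives an aryl–Rh species that binds the C2=C3 bond of 12 and inserts it with the aryl group going to the β-carbon C2, and water protonates the resulting oxa-π-allyl rhodium enolate at C3, freeing 13 and restoring Rh–OH. This is the Hayashi–Miyaura reaction (Rh-catalysed asymmetric 1,4-addition of arylboronic acids), which has close precedent on chromones bearing oxygen substituents in ring A when electron-poor biaryl bisphosphines are used. No ring is closed; ring C merely passes from the flat 4-pyranone to the 2,3-dihydro level of the target. C2 is the only new stereocentre and is under pure catalyst control: the C2-symmetric (S)-ligand leaves open only the quadrant in which the chromone binds through its C2 Re face, so syn-carborhodation should give (2S). The step needs 1,4- over 1,2-addition and selectivity for the enone over the prenyl alkene, which the substrate secures because the C4 carbonyl is a vinylogous ester flanked by the peri 5-OTBS group and an unactivated trisubstituted alkene does not insert into aryl–Rh. The base-free, near-neutral medium should keep the aryl silyl ethers in place and prevent retro-oxa-Michael opening of 13, so the new stereocentre is not scrambled, while the excess of 10 offsets protodeboronation.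

Step 7
Reactants: 13 (2S)-tris-TBS flavanone
Product: 14 monotesone A, (2S)-5,7-dihydroxy-2-{3-hydroxy-4-[(3-methylbut-2-en-1-yl)oxy]phenyl}-2,3-dihydro-4H-chromen-4-one
Conditions: KHF2 (7.5 equiv), MeOH/THF 2:1, rt
Reagents that add atoms: none
Why: Fluoride-induced cleavage of aryl silyl ethers in a bifluoride-buffered, weakly acidic medium releases phenols rather than phenoxides, so neither base-induced retro-oxa-Michael opening of ring C (further disfavoured because O4' is alkylated and no quinone methide can form) nor acid cleavage of the prenyl ether should occur, and C2 stays (S).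

## Compound list

1 | 4-bromo-2-iodophenol | Oc1ccc(Br)cc1I | starting material
2 | 1-bromo-3-methylbut-2-ene (prenyl bromide) | CC(C)=CCBr | starting material
3 | 4-bromo-2-iodo-1-[(3-methylbut-2-en-1-yl)oxy]benzene | CC(C)=CCOc1ccc(Br)cc1I | intermediate
4 | {5-bromo-2-[(3-methylbut-2-en-1-yl)oxy]phenyl}magnesium chloride (not isolated) | CC(C)=CCOc1ccc(Br)cc1[Mg]Cl | intermediate
5 | dimethyl {5-bromo-2-[(3-methylbut-2-en-1-yl)oxy]phenyl}boronate (not isolated) | CC(C)=CCOc1ccc(Br)cc1B(OC)OC | intermediate
6 | 5-bromo-2-[(3-methylbut-2-en-1-yl)oxy]phenol | CC(C)=CCOc1ccc(Br)cc1O | intermediate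
7 | {5-bromo-2-[(3-methylbut-2-en-1-yl)oxy]phenoxy}(tert-butyl)dimethylsilane | CC(C)=CCOc1ccc(Br)cc1O[Si](C)(C)C(C)(C)C | intermediate
8 | {3-[(tert-butyldimethylsilyl)oxy]-4-[(3-methylbut-2-en-1-yl)oxy]phenyl}lithium (not isolated) | CC(C)=CCOc1ccc([Li])cc1O[Si](C)(C)C(C)(C)C | intermediate
9 | lithium {3-[(tert-butyldimethylsilyl)oxy]-4-[(3-methylbut-2-en-1-yl)oxy]phenyl}triisopropoxyborate (not isolated) | [Li+].CC(C)=CCOc1ccc(cc1O[Si](C)(C)C(C)(C)C)[B-](OC(C)C)(OC(C)C)OC(C)C | intermediate
10 | {3-[(tert-butyldimethylsilyl)oxy]-4-[(3-methylbut-2-en-1-yl)oxy]phenyl}boronic acid | CC(C)=CCOc1ccc(B(O)O)cc1O[Si](C)(C)C(C)(C)C | intermediate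
11 | 5,7-dihydroxy-4H-chromen-4-one | O=c1ccoc2cc(O)cc(O)c12 | starting material
12 | 5,7-bis[(tert-butyldimethylsilyl)oxy]-4H-chromen-4-one | O=c1ccoc2cc(O[Si](C)(C)C(C)(C)C)cc(O[Si](C)(C)C(C)(C)C)c12 | intermediate
13 | (2S)-5,7-bis[(tert-butyldimethylsilyl)oxy]-2-{3-[(tert-butyldimethylsilyl)oxy]-4-[(3-methylbut-2-en-1-yl)oxy]phenyl}-2,3-dihydro-4H-chromen-4-one | CC(C)=CCOc1ccc([C@@H]2CC(=O)c3c(O[Si](C)(C)C(C)(C)C)cc(O[Si](C)(C)C(C)(C)C)cc3O2)cc1O[Si](C)(C)C(C)(C)C | intermediate
14 | monotesone A | CC(C)=CCOc1ccc([C@@H]2CC(=O)c3c(O)cc(O)cc3O2)cc1O | target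

## Step count and risks

Total step count: 7. Longest linear sequence: 6 steps (1 → 3 → 6 → 7 → 10 → 13 → 14).

**Step 6.**
- What may go wrong: carborhodation of the electron-rich, doubly donor-substituted chromone may be sluggish, so protodeboronation of the electron-rich boronic acid uses up the nucleophile. Facial selectivity may also be incomplete.
- Fallback: it sets out from 7 (through aryllithium 8) and 12 and replaces the protic boron chemistry by an aprotic, Lewis-acid-assisted variant.
  - Aryllithium 8 is transmetalated with ZnCl2 to the arylzinc chloride F1.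
  - F1 is added to 12 with [RhCl(C2H4)2]2/(S)-BINAP in THF at 20 °C in the presence of Me3SiCl. The chlorosilane activates the C4 carbonyl and traps the enolate as the (2S)-4-(trimethylsilyloxy)-2H-chromene F2, so neither protodemetalation by water nor ring opening can intervene.
  - Brief treatment of F2 with aqueous citric acid in THF cleaves only the enol silane, and the sequence comes back to the route at 13.

**Step 5.**
- What may go wrong: silylation of the chelated 5-OH may be incomplete, or the peri 5-O-silyl group may be lost during chromatography.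
- Fallback: it sets out from 11 and gives up protection of O5.
  - TBSCl (1.05 equiv) and imidazole in DMF at 0 °C silylate only the free 7-OH, giving 7-[(tert-butyldimethylsilyl)oxy]-5-hydroxy-4H-chromen-4-one F3. Its internal O5–H···O=C4 hydrogen bond should raise the electrophilicity of C2.
  - F3 is coupled with 10 under the catalyst of step 6 to give the (2S)-5-hydroxyflavanone bis-silyl ether F4.
  - KHF2 in MeOH/THF removes the two silyl groups of F4, so the sequence comes back to the route at 14.

**Step 4.**
- What may go wrong: butyllithium may attack silicon or the allylic O–CH2 position, or the silyl group or the boron may be lost during acidic hydrolysis and isolation of an amphiphilic boronic acid.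
- Fallback: it sets out from 7 and avoids organolithium chemistry.
  - Miyaura borylation (B2pin2, PdCl2(dppf), KOAc, dioxane, 80 °C) gives the chromatographable pinacol boronate F5.
  - The diol of F5 is cleaved oxidatively (NaIO4, NH4OAc, acetone/H2O, rt; the prenyl alkene is inert to periodate), so the sequence comes back to the route at 10.

## Further compounds

F1 | step 6 | {3-[(tert-butyldimethylsilyl)oxy]-4-[(3-methylbut-2-en-1-yl)oxy]phenyl}zinc chloride | CC(C)=CCOc1ccc([Zn]Cl)cc1O[Si](C)(C)C(C)(C)C
F2 | step 6 | (2S)-5,7-bis[(tert-butyldimethylsilyl)oxy]-2-{3-[(tert-butyldimethylsilyl)oxy]-4-[(3-methylbut-2-en-1-yl)oxy]phenyl}-4-[(trimethylsilyl)oxy]-2H-chromene | CC(C)=CCOc1ccc([C@@H]2C=C(O[Si](C)(C)C)c3c(O[Si](C)(C)C(C)(C)C)cc(O[Si](C)(C)C(C)(C)C)cc3O2)cc1O[Si](C)(C)C(C)(C)C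
F3 | step 5 | 7-[(tert-butyldimethylsilyl)oxy]-5-hydroxy-4H-chromen-4-one | O=c1ccoc2cc(O[Si](C)(C)C(C)(C)C)cc(O)c12
F4 | step 5 | (2S)-7-[(tert-butyldimethylsilyl)oxy]-2-{3-[(tert-butyldimethylsilyl)oxy]-4-[(3-methylbut-2-en-1-yl)oxy]phenyl}-5-hydroxy-2,3-dihydro-4H-chromen-4-one | CC(C)=CCOc1ccc([C@@H]2CC(=O)c3c(O)cc(O[Si](C)(C)C(C)(C)C)cc3O2)cc1O[Si](C)(C)C(C)(C)C
F5 | step 4 | tert-butyldimethyl{2-[(3-methylbut-2-en-1-yl)oxy]-5-(4,4,5,5-tetramethyl-1,3,2-dioxaborolan-2-yl)phenoxy}silane | CC(C)=CCOc1ccc(B2OC(C)(C)C(C)(C)O2)cc1O[Si](C)(C)C(C)(C)C
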